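**Strategy.** The route rests on disconnecting ring A at C1–C10 and ring B at C5–C6, which unravels the chlorodecalin to an open-chain trienone. In one operation TiCl4 triggers an enone-initiated cation–olefin bicyclization: C5 of the E-trisubstituted C5=C10 alkene adds to the vinyl ketone terminus C6, the resulting C10 cation is captured by the terminal vinyl group through C1, and the C2 cation takes up chloride. The step exploits the 1,3-relationship in ring A between the quaternary C10 (C20 methyl) and the equatorial C2 chloride, flanked by the axial C19 and C20 methyls. The precursor is a vinyl ketone carrying one quaternary stereocentre (C4).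

Key step: step 9

Remark: labdane numbering (C1–C20) is used throughout; starting materials 1, 7, 18 and 19 and all reagents are taken as purchasable.

**Step 1**
Reactants: 1 pent-1-en-4-yne
Product: 3 (2E)-3-methylhexa-2,5-dien-1-ol, via alkenylalane 2 (not isolated)
Conditions: Me3Al (2 equiv), Cp2ZrCl2 (0.2 equiv), CH2Cl2, 0 to 23 °C; then (CH2O)n, THF, 0 to 23 °C; aqueous work-up
Reagents that add atoms: trimethylaluminium, C[Al](C)C; paraformaldehyde (as formaldehyde), C=O
Why: Negishi zirconium-catalysed carboalumination adds methyl and aluminium syn across the alkyne with methyl on the internal carbon, and hydroxymethylation of the alkenylalane with retention should give the E allylic alcohol while the isolated alkene stays inert.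

**Step 2**
Reactants: 3 (2E)-3-methylhexa-2,5-dien-1-ol
Product: 4 [(2S,3S)-3-methyl-3-(prop-2-en-1-yl)oxiran-2-yl]methanol
Conditions: Ti(OiPr)4 (10 mol %), L-(+)-diethyl tartrate (12 mol %), t-BuOOH (2 equiv), 4 Å molecular sieves, CH2Cl2, −20 °C
Reagents that add atoms: tert-butyl hydroperoxide, CC(C)(C)OO
Why: Sharpless asymmetric epoxidation touches only the allylic alcohol alkene and, by analogy with geraniol and the L-(+)-tartrate ligand, should give the (2S,3S) epoxide that later becomes C4.

**Step 3**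
Reactants: 4 [(2S,3S)-3-methyl-3-(prop-2-en-1-yl)oxiran-2-yl]methanol
Product: 5 tert-butyl{[(2S,3S)-3-methyl-3-(prop-2-en-1-yl)oxiran-2-yl]methoxy}diphenylsilane
Conditions: TBDPSCl (1.1 equiv), imidazole (2 equiv), CH2Cl2, 23 °C
Reagents that add atoms: tert-butyl(chloro)diphenylsilane, CC(C)(C)[Si](Cl)(c1ccccc1)c1ccccc1
Why: Standard silylation of the primary alcohol installs the bulky silyl ether that the rearrangement needs and that later steers the bicyclization.

**Step 4**
Reactants: 5 tert-butyl{[(2S,3S)-3-methyl-3-(prop-2-en-1-yl)oxiran-2-yl]methoxy}diphenylsilane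
Product: 6 (2S)-2-{[(tert-butyldiphenylsilyl)oxy]methyl}-2-methylpent-4-enal
Conditions: methylaluminium bis(4-bromo-2,6-di-tert-butylphenoxide) (2 equiv), CH2Cl2, −78 to −40 °C
Reagents that add atoms: none
Why: The bulky organoaluminium Lewis acid opens the epoxide at its tertiary carbon while the silyloxymethyl group migrates anti (semipinacol-type 1,2-shift with inversion), so the epoxide chirality should be transferred to the quaternary C4 of the β-silyloxy aldehyde.

**Step 5**
Reactants: 7 (2E)-3-iodobut-2-enoic acid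
Product: 9 (2E)-3-iodo-N-methoxy-N-methylbut-2-enamide, via acid chloride 8 (not isolated)
Conditions: (COCl)2 (1.2 equiv), DMF (cat.), CH2Cl2, 0 to 23 °C; then MeNHOMe·HCl (1.3 equiv), pyridine (3 equiv), 0 °C
Reagents that add atoms: N,O-dimethylhydroxylamine hydrochloride, CNOC.Cl
Why: Acid chloride formation and aminolysis give the Weinreb amide without disturbing the vinyl iodide geometry.

**Step 6**
Reactants: 6 (2S)-2-{[(tert-butyldiphenylsilyl)oxy]methyl}-2-methylpent-4-enal; 9 (2E)-3-iodo-N-methoxy-N-methylbut-2-enamide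
Product: 10 (2E,5S)-5-{[(tert-butyldiphenylsilyl)oxy]methyl}-4-hydroxy-N-methoxy-N,3,5-trimethylocta-2,7-dienamide (both carbinol epimers)
Conditions: CrCl2 (4 equiv), NiCl2 (2 mol %), DMSO/THF, 23 °C
Reagents that add atoms: none
Why: The Nozaki–Hiyama–Kishi coupling tolerates the hindered α-quaternary aldehyde and the Weinreb amide and keeps the E geometry, and the new carbinol centre (C5) is erased in the next step.

**Step 7**
Reactants: 10 (2E,5S)-5-{[(tert-butyldiphenylsilyl)oxy]methyl}-4-hydroxy-N-methoxy-N,3,5-trimethylocta-2,7-dienamide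
Product: 11 ethyl (4E,6R)-6-{[(tert-butyldiphenylsilyl)oxy]methyl}-3-[methoxy(methyl)carbamoyl]-4,6-dimethylnona-4,8-dienoate (both C3 epimers)
Conditions: MeC(OEt)3 (10 equiv), EtCO2H (0.1 equiv), 140 °C, distilling off EtOH
Reagents that add atoms: triethyl orthoacetate, CC(OCC)(OCC)OCC
Why: The Johnson–Claisen rearrangement through a chair with the bulky C4 group equatorial should form the C9–C11 bond and the E C5=C10 alkene (C4 cis to the C20 methyl), while C9 arises as a mixture that is equilibrated in step 9.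

**Step 8**
Reactants: 11 ethyl (4E,6R)-6-{[(tert-butyldiphenylsilyl)oxy]methyl}-3-[methoxy(methyl)carbamoyl]-4,6-dimethylnona-4,8-dienoate
Product: 12 ethyl (4E,6R)-6-{[(tert-butyldiphenylsilyl)oxy]methyl}-4,6-dimethyl-3-(prop-2-enoyl)nona-4,8-dienoate (both C3 epimers)
Conditions: CH2=CHMgBr (1.3 equiv), THF, −78 to −30 °C; poured into cold 1 M HCl
Reagents that add atoms: vinylmagnesium bromide, C=C[Mg]Br
Why: In this Weinreb ketone synthesis the chelated tetrahedral adduct stops at the ketone stage, the amide should react before the ethyl ester at low temperature, and the cold acidic quench prevents conjugate addition of the released amine.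

**Step 9**
Reactants: 12 ethyl (4E,6R)-6-{[(tert-butyldiphenylsilyl)oxy]methyl}-4,6-dimethyl-3-(prop-2-enoyl)nona-4,8-dienoate
Product: 15 ethyl 2α-chloro-18-[(tert-butyldiphenylsilyl)oxy]-8-oxo-13,14,15,16,17-pentanorlabdan-12-oate, via titanium enolate 13 (not isolated), via C9-epimeric keto ester 14 (not isolated)
Conditions: TiCl4 (3 equiv), 2,6-di-tert-butyl-4-methylpyridine (0.3 equiv), CH2Cl2, −78 °C; saturated aqueous NaHCO3; then DBU (0.3 equiv), CH2Cl2, 23 °C
Reagents that add atoms: titanium tetrachloride, Cl[Ti](Cl)(Cl)Cl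
Why: TiCl4 activates the vinyl ketone, C5 of the C5=C10 alkene attacks C6 (ring B, 6-endo-trig at the enone, giving titanium enolate 13), the tertiary C10 cation is attacked by C1 of the terminal vinyl group (ring A, 6-endo, Markovnikov) and chloride quenches the secondary C2 cation. The closest known reaction type is the Lewis acid-promoted enone-initiated cation–olefin polycyclization with Prins-type halide termination. Both rings should close through a chair–chair transition state with antiperiplanar addition across the E alkene, which fixes the trans ring fusion (5α-H, 10β-CH3). The only stereocentre carried over from 12, C4, selects the alkene face by placing its large CH2OSi group equatorial and its methyl axial beside the C20 methyl. Chloride should enter C2 equatorially, anti to the new C1–C10 bond, because the axial face is screened by the C19 and C20 methyls, and C9, epimerisable next to the C8 ketone, is set by the DBU equilibration to the equatorial side chain. The step needs the trisubstituted alkene alone to initiate and chloride to terminate: only that alkene can reach C6 in a six-membered array, excess TiCl4 keeps the C12 ester complexed and non-nucleophilic, and the hindered pyridine suppresses proton-initiated paths.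

**Step 10**
Reactants: 15 ethyl 2α-chloro-18-[(tert-butyldiphenylsilyl)oxy]-8-oxo-13,14,15,16,17-pentanorlabdan-12-oate
Product: 16 ethyl 2α-chloro-18-[(tert-butyldiphenylsilyl)oxy]-13,14,15,16-tetranorlabd-8(17)-en-12-oate
Conditions: Ph3PCH3Br (3 equiv), KOt-Bu (2.8 equiv), THF, 0 to 45 °C
Reagents that add atoms: methyltriphenylphosphonium bromide, C[P+](c1ccccc1)(c1ccccc1)c1ccccc1.[Br-]
Why: Wittig methylenation of the C8 ketone beside an ester follows the behaviour of 8-oxolabdanes, and the equatorial C2 chloride, lacking an antiperiplanar hydrogen and flanked by neopentyl-like carbons, should resist elimination and substitution.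

**Step 11**
Reactants: 16 ethyl 2α-chloro-18-[(tert-butyldiphenylsilyl)oxy]-13,14,15,16-tetranorlabd-8(17)-en-12-oate
Product: 17 2α-chloro-18-[(tert-butyldiphenylsilyl)oxy]-13,14,15,16-tetranorlabd-8(17)-en-12-al
Conditions: i-Bu2AlH (1.1 equiv), CH2Cl2, −78 °C; aqueous Rochelle salt
Reagents that add atoms: none
Why: Partial reduction of the ester at −78 °C through the stable tetrahedral aluminate should stop at the aldehyde, and the chloride, alkene and silyl ether are inert.

**Step 12**
Reactants: 18 (4R)-4-benzyl-1,3-oxazolidin-2-one; 19 3-cyanopropanoic acid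
Product: 21 (4R)-4-benzyl-3-(3-cyanopropanoyl)-1,3-oxazolidin-2-one, via mixed pivalic anhydride 20 (not isolated)
Conditions: t-BuCOCl (1.05 equiv), Et3N (2.5 equiv), THF, −20 °C; then 18, LiCl (1.1 equiv), 23 °C
Reagents that add atoms: none
Why: N-Acylation of the oxazolidinone through the mixed pivalic anhydride with LiCl activation is a standard preparation of Evans imides.

**Step 13**
Reactants: 17 2α-chloro-18-[(tert-butyldiphenylsilyl)oxy]-13,14,15,16-tetranorlabd-8(17)-en-12-al; 21 (4R)-4-benzyl-3-(3-cyanopropanoyl)-1,3-oxazolidin-2-one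
Product: 23 (4R)-4-benzyl-3-[(12S,13R)-2α-chloro-18-(tert-butyldiphenylsilyloxy)-12-hydroxy-15-nitrilolabd-8(17)-en-16-oyl]-1,3-oxazolidin-2-one, via dibutylboron enolate 22 (not isolated)
Conditions: Bu2BOTf (1.2 equiv), i-Pr2NEt (1.4 equiv), CH2Cl2, −78 to 0 °C; then 17, −78 to 0 °C; pH 7 buffer, MeOH, 30 % H2O2, 0 °C
Reagents that add atoms: none
Why: In this Evans syn-aldol the Z boron enolate reacts through a Zimmerman–Traxler chair on the face away from the benzyl group, so the (R) auxiliary should set 12S and 13R regardless of the remote substrate centres, and only the imide α-position is enolised.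

**Step 14**
Reactants: 23 (4R)-4-benzyl-3-[(12S,13R)-2α-chloro-18-(tert-butyldiphenylsilyloxy)-12-hydroxy-15-nitrilolabd-8(17)-en-16-oyl]-1,3-oxazolidin-2-one
Product: 25 18-O-(tert-butyldiphenylsilyl)haterumaimide J, via primary amide 24 (not isolated)
Conditions: [PtH{(PMe2O)2H}(PMe2OH)] (5 mol %), EtOH/H2O (4:1), 80 °C; then K2CO3 (1.5 equiv), MeOH, 0 °C; aqueous NH4Cl
Reagents that add atoms: water, O
Why: Neutral Ghaffar–Parkins hydration turns the nitrile into the primary amide, whose nitrogen should then displace the oxazolidinone by 5-exo-trig acyl substitution under mild base and close the succinimide without touching C12 or C13.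

**Step 15**
Reactants: 25 18-O-(tert-butyldiphenylsilyl)haterumaimide J
Product: 26 haterumaimide J
Conditions: HF·pyridine, THF/pyridine, 0 to 23 °C
Reagents that add atoms: none
Why: Fluoride under weakly acidic conditions should cleave the neopentyl silyl ether while leaving the base-sensitive β-hydroxy imide, the exocyclic alkene and the chloride intact.

**Compound list**

1 | pent-1-en-4-yne | C#CCC=C | starting material
2 | (E)-dimethyl(2-methylpenta-1,4-dien-1-yl)alane | C[Al](C)/C=C(\C)CC=C | intermediate (not isolated)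
3 | (2E)-3-methylhexa-2,5-dien-1-ol | OC/C=C(C)/CC=C | intermediate
4 | [(2S,3S)-3-methyl-3-(prop-2-en-1-yl)oxiran-2-yl]methanol | C=CC[C@]1(C)O[C@H]1CO | intermediate
5 | tert-butyl{[(2S,3S)-3-methyl-3-(prop-2-en-1-yl)oxiran-2-yl]methoxy}diphenylsilane | C=CC[C@]1(C)O[C@H]1CO[Si](c1ccccc1)(c1ccccc1)C(C)(C)C | intermediate
6 | (2S)-2-{[(tert-butyldiphenylsilyl)oxy]methyl}-2-methylpent-4-enal | O=C[C@](C)(CO[Si](c1ccccc1)(c1ccccc1)C(C)(C)C)CC=C | intermediate
7 | (2E)-3-iodobut-2-enoic acid | C/C(I)=C\C(=O)O | starting material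
8 | (2E)-3-iodobut-2-enoyl chloride | C/C(I)=C\C(=O)Cl | intermediate (not isolated)
9 | (2E)-3-iodo-N-methoxy-N-methylbut-2-enamide | C/C(I)=C\C(=O)N(C)OC | intermediate
10 | (2E,5S)-5-{[(tert-butyldiphenylsilyl)oxy]methyl}-4-hydroxy-N-methoxy-N,3,5-trimethylocta-2,7-dienamide, carbinol epimers | CON(C)C(=O)/C=C(\C)C(O)[C@](C)(CO[Si](c1ccccc1)(c1ccccc1)C(C)(C)C)CC=C | intermediate
11 | ethyl (4E,6R)-6-{[(tert-butyldiphenylsilyl)oxy]methyl}-3-[methoxy(methyl)carbamoyl]-4,6-dimethylnona-4,8-dienoate, C3 epimers | CON(C)C(=O)C(CC(=O)OCC)/C(C)=C/[C@](C)(CO[Si](c1ccccc1)(c1ccccc1)C(C)(C)C)CC=C | intermediate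
12 | ethyl (4E,6R)-6-{[(tert-butyldiphenylsilyl)oxy]methyl}-4,6-dimethyl-3-(prop-2-enoyl)nona-4,8-dienoate, C3 epimers | C=CC(=O)C(CC(=O)OCC)/C(C)=C/[C@](C)(CO[Si](c1ccccc1)(c1ccccc1)C(C)(C)C)CC=C | intermediate
13 | trichlorotitanium C7=C8 enolate of the cyclized chloro keto ester | Cl[Ti](Cl)(Cl)OC1=CC[C@H]2[C@](C)(CO[Si](c3ccccc3)(c3ccccc3)C(C)(C)C)C[C@H](Cl)C[C@]2(C)C1CC(=O)OCC | intermediate (not isolated)
14 | ethyl 2α-chloro-18-[(tert-butyldiphenylsilyl)oxy]-8-oxo-13,14,15,16,17-pentanorlabdan-12-oate, C9 epimers | O=C1CC[C@H]2[C@](C)(CO[Si](c3ccccc3)(c3ccccc3)C(C)(C)C)C[C@H](Cl)C[C@]2(C)C1CC(=O)OCC | intermediate (not isolated)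
15 | ethyl 2α-chloro-18-[(tert-butyldiphenylsilyl)oxy]-8-oxo-13,14,15,16,17-pentanorlabdan-12-oate (5α-H, 9α-H, 10β-CH3, 4β-CH3) | O=C1CC[C@H]2[C@](C)(CO[Si](c3ccccc3)(c3ccccc3)C(C)(C)C)C[C@H](Cl)C[C@]2(C)[C@H]1CC(=O)OCC | intermediate
16 | ethyl 2α-chloro-18-[(tert-butyldiphenylsilyl)oxy]-13,14,15,16-tetranorlabd-8(17)-en-12-oate | C=C1CC[C@H]2[C@](C)(CO[Si](c3ccccc3)(c3ccccc3)C(C)(C)C)C[C@H](Cl)C[C@]2(C)[C@H]1CC(=O)OCC | intermediate
17 | 2α-chloro-18-[(tert-butyldiphenylsilyl)oxy]-13,14,15,16-tetranorlabd-8(17)-en-12-al | C=C1CC[C@H]2[C@](C)(CO[Si](c3ccccc3)(c3ccccc3)C(C)(C)C)C[C@H](Cl)C[C@]2(C)[C@H]1CC=O | intermediate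
18 | (4R)-4-benzyl-1,3-oxazolidin-2-one | O=C1N[C@H](Cc2ccccc2)CO1 | starting material
19 | 3-cyanopropanoic acid | N#CCCC(=O)O | starting material
20 | 3-cyanopropanoic 2,2-dimethylpropanoic anhydride | CC(C)(C)C(=O)OC(=O)CCC#N | intermediate (not isolated)
21 | (4R)-4-benzyl-3-(3-cyanopropanoyl)-1,3-oxazolidin-2-one | N#CCCC(=O)N1[C@H](Cc2ccccc2)COC1=O | intermediate
22 | (Z)-dibutylboron enolate of 21 | CCCCB(CCCC)O/C(N1[C@H](Cc2ccccc2)COC1=O)=C\CC#N | intermediate (not isolated)
23 | (4R)-4-benzyl-3-[(12S,13R)-2α-chloro-18-(tert-butyldiphenylsilyloxy)-12-hydroxy-15-nitrilolabd-8(17)-en-16-oyl]-1,3-oxazolidin-2-one | C=C1CC[C@H]2[C@](C)(CO[Si](c3ccccc3)(c3ccccc3)C(C)(C)C)C[C@H](Cl)C[C@]2(C)[C@H]1C[C@H](O)[C@H](C(=O)N1[C@H](Cc2ccccc2)COC1=O)CC#N | intermediate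
24 | primary amide from hydration of the nitrile of 23 | C=C1CC[C@H]2[C@](C)(CO[Si](c3ccccc3)(c3ccccc3)C(C)(C)C)C[C@H](Cl)C[C@]2(C)[C@H]1C[C@H](O)[C@H](C(=O)N1[C@H](Cc2ccccc2)COC1=O)CC(N)=O | intermediate (not isolated)
25 | 18-O-(tert-butyldiphenylsilyl)haterumaimide J | C=C1CC[C@H]2[C@](C)(CO[Si](c3ccccc3)(c3ccccc3)C(C)(C)C)C[C@H](Cl)C[C@]2(C)[C@H]1C[C@H](O)[C@H]1CC(=O)NC1=O | intermediate
26 | haterumaimide J | C=C1CC[C@H]2[C@](C)(CO)C[C@H](Cl)C[C@]2(C)[C@H]1C[C@H](O)[C@H]1CC(=O)NC1=O | target

**Step count and risks**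

Total steps: 15. Longest linear sequence: 13 (steps 1–4, 6–11 and 13–15).

Steps most likely to fail:

1. Step 9. The C10 or C2 cation may shed a proton, or be intercepted by the C12 ester oxygen, before ring A closes and chloride is delivered; discrimination of the two alkene faces by C4 may also be incomplete. Fallback: setting out from 12, the bicyclization would be run with MeAlCl2 in CH2Cl2 at −78 °C, a Lewis acid that scavenges protons and offers no nucleophilic chloride, so that the C2 cation ends by proton loss. After the same DBU equilibration this should give the ring A olefins, the Δ2 keto ester F1 and its Δ1 isomer F2. Hydrogenation of both (H2, Pd/C, EtOAc) converges on the saturated keto ester F3. Chlorine is then introduced by site-selective radical C–H chlorination (N-chloro-N-tert-butyl-3,5-bis(trifluoromethyl)benzamide, Cs2CO3, benzene, visible light), which on trans-decalins of this kind attacks the unhindered, electron-rich C2 methylene from the equatorial face. This returns to 15.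

2. Step 8. The Grignard reagent may enolise the doubly activated C9–H, which would also move the C5=C10 alkene into conjugation, instead of adding to the amide. Fallback: from 11, the far less basic ethynylmagnesium bromide (HC≡CMgBr, THF, −78 to 0 °C, acidic quench) would add to the Weinreb amide to give the ynone F4. Semihydrogenation of the terminal alkyne (H2, Pd/CaCO3 poisoned with Pb(OAc)2, quinoline, EtOAc) would then give 12.

3. Step 14. Retro-aldol cleavage or epimerisation at C13 may occur under the basic ring closure. Fallback: from 23, the auxiliary would first be removed with LiOH/H2O2 (THF/H2O, 0 °C) to give the β-hydroxy acid nitrile F5. The same platinum-catalysed hydration would give the amide acid F6. Ring closure by carboxyl activation (1,1'-carbonyldiimidazole, DMAP, THF, 50 °C), the way glutarimides are closed from amide acids, returns to 25.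

**Further compounds**

F1 | step 9 | ethyl 18-[(tert-butyldiphenylsilyl)oxy]-8-oxo-13,14,15,16,17-pentanorlabd-2-en-12-oate | O=C1CC[C@H]2[C@](C)(CO[Si](c3ccccc3)(c3ccccc3)C(C)(C)C)C=CC[C@]2(C)[C@H]1CC(=O)OCC
F2 | step 9 | ethyl 18-[(tert-butyldiphenylsilyl)oxy]-8-oxo-13,14,15,16,17-pentanorlabd-1-en-12-oate | O=C1CC[C@H]2[C@](C)(CO[Si](c3ccccc3)(c3ccccc3)C(C)(C)C)CC=C[C@]2(C)[C@H]1CC(=O)OCC
F3 | step 9 | ethyl 18-[(tert-butyldiphenylsilyl)oxy]-8-oxo-13,14,15,16,17-pentanorlabdan-12-oate | O=C1CC[C@H]2[C@](C)(CO[Si](c3ccccc3)(c3ccccc3)C(C)(C)C)CCC[C@]2(C)[C@H]1CC(=O)OCC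
F4 | step 8 | ethyl (4E,6R)-6-{[(tert-butyldiphenylsilyl)oxy]methyl}-4,6-dimethyl-3-(prop-2-ynoyl)nona-4,8-dienoate, C3 epimers | C#CC(=O)C(CC(=O)OCC)/C(C)=C/[C@](C)(CO[Si](c1ccccc1)(c1ccccc1)C(C)(C)C)CC=C
F5 | step 14 | (12S,13R)-2α-chloro-18-[(tert-butyldiphenylsilyl)oxy]-12-hydroxy-15-nitrilolabd-8(17)-en-16-oic acid | C=C1CC[C@H]2[C@](C)(CO[Si](c3ccccc3)(c3ccccc3)C(C)(C)C)C[C@H](Cl)C[C@]2(C)[C@H]1C[C@H](O)[C@H](C(=O)O)CC#N
F6 | step 14 | (12S,13R)-15-amino-2α-chloro-18-[(tert-butyldiphenylsilyl)oxy]-12-hydroxy-15-oxolabd-8(17)-en-16-oic acid | C=C1CC[C@H]2[C@](C)(CO[Si](c3ccccc3)(c3ccccc3)C(C)(C)C)C[C@H](Cl)C[C@]2(C)[C@H]1C[C@H](O)[C@H](C(=O)O)CC(N)=O
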